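Each left-handed product costs one partner, and partner is charged at 50.0% of the two substrates together. Left-handed substrate plus left-handed product holds near that figure: 49.2% at the last midnight reading, 50.4% at the last winter reading.

| flask | left-handed substrate | right-handed substrate | partner | free catalyst | temperature | remark | time |
|---|---|---|---|---|---|---|---|
| midnight | 0.050 M | 0.050 M | 0.050 M | 0.050 mM | 75 °C | run made earlier |  |
| winter | 0.050 M | 0.050 M | 0.050 M | 0.20 mM | 108 °C | run made earlier |  |
| west | 0.050 M | 0.050 M | 0.0500 M | 0.10 mM | 60 °C |  | 6.0 min |
| east | 0.050 M | 0.050 M | 0.0500 M | 0.10 mM | 90 °C |  | 6.0 min |
| south | 0.050 M | 0.050 M | 0.0500 M | 0.10 mM | 120 °C |  | 6.0 min |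

| run | time / s | left-handed product / % | left-handed substrate / % |
|---|---|---|---|
| midnight | 20.0 | 9.9 | 38.5 |
| midnight | 40.0 | 21.3 | 29.9 |
| midnight | 60.0 | 23.2 | 25.0 |
| midnight | 80.0 | 26.3 | 24.5 |
| midnight | 120 | 28.8 | 20.4 |
| winter | 10.0 | 26.0 | 24.0 |
| winter | 12.0 | 27.4 | 23.0 |
| winter | 15.0 | 29.6 | 19.6 |
| winter | 20.0 | 32.3 | 18.1 |

(scatter of a reading: 1 percentage point)

- free catalyst is single-handed; left-handed substrate and right-handed substrate are mirror images of each other, charged as a racemate, each of them at the stated concentration

- which flask leads in amount of left-handed product, in percent of the left-handed substrate and right-handed substrate together charged ("all alike" within 1.5 percentage points) (west / east / south / all alike)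
- how much left-handed product is there at the end, in percent of the left-handed substrate and right-handed substrate together charged: west
- how much left-handed product is there at the end, in percent of the left-handed substrate and right-handed substrate together charged: east
- how much left-handed product is there at the end, in percent of the left-handed substrate and right-handed substrate together charged: south

You can do two extreme flasks in the head. A perfectly selective catalyst turns the partner charge into left-handed product, 50.0%. A catalyst blind to handedness splits partner evenly, giving 25.0%. The midnight run has passed that with 28.8%, so the flask lies between.

To place it, I take the catalyst as steady, so that the log slope of left-handed substrate follows partner. I then replace each window of the midnight run by its mean: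

first window: slope 0.0131 s⁻¹, mean product 4.95%

last window: slope 0.00458 s⁻¹, mean product 27.6%

slope ratio: 0.350

share = (last product − ratio × first product) / (charge − ratio × charge) = 0.795

This is the left share: the part of the partner taken up by the two substrates that ends as left-handed product, the working form of a selectivity factor. The winter run, read the same way, gives 0.718; that run differs from the midnight run in temperature and catalyst charge, so I carry both figures as a range.

My reckoning is therefore left share × partner charge, 35.9% to 39.8%, for a flask whose catalyst and partner keep working. The winter readings stop at 20.0 s, and the flasks run 18.0 times longer, so I hold this as the upper side for south.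

The forecast said all alike, with west 38.3%, east 38.3% and south 37.5%, since “product is set by selectivity”.

The flasks give west 40.4%, east 36.1% and south 20.5%, so west leads.

    partner + free catalyst + left-handed substrate → free catalyst + left-handed product (k = 2.60 × 10⁵ M⁻² min⁻¹, Ea = 31.0 kJ mol⁻¹)
    free catalyst → spent catalyst (k = 0.0510 min⁻¹, Ea = 91.0 kJ mol⁻¹)
    partner → decomposed reagent (k = 0.00430 min⁻¹, Ea = 107 kJ mol⁻¹)
    partner → decomposition product (k = 4.00 × 10⁻⁴ min⁻¹, Ea = 112 kJ mol⁻¹)
    partner + free catalyst + right-handed substrate → free catalyst + right-handed product (k = 21000 M⁻² min⁻¹, Ea = 39.0 kJ mol⁻¹)
    (constants at 60 °C)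

At the left share, south's product reckons to 0.0258 M of partner through the catalyst, half of the charge, while 0.0234 M stands in south as decomposed reagent. By 3.00 min, south's free catalyst stood at 0% and its partner at 0.234%. Sparing the catalyst its loss to spent catalyst lifts south to 31.7%, which closes a part of the gap. A neighbour flask, west with 0.013 M of partner, reckons at 10.3% and gives 11.8%.

The readings were computed with made-up constants; noise was put on by code.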